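(All runs come from a simulation on assumed constants; scatter was added.)

In a one-step world, substrate and reagent pass one to one into product at a rate proportional to c_substrate·c_reagent·c_free catalyst, and the smaller charge, the limiting reagent, caps the product.

| flask | substrate | reagent | free catalyst | remark |
|---|---|---|---|---|
| south | 10 mM | 12 mM | 20 µM | run made earlier |
| north | 40 mM | 12 mM | 20 µM | run made earlier |
| flask | 20 mM | 12.0 mM | 20 µM |  |

| run | time / min | product / % |
|---|---|---|
| south | 1.33 | 29 |
| south | 2.00 | 39 |
| south | 3.00 | 48 |
| south | 5.00 | 61 |
| south | 10.0 | 74 |
| south | 15.0 | 80 |
| north | 2.50 | 23 |
| north | 5.00 | 28 |
| north | 8.00 | 31 |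
| north | 10.0 | 31 |
| north | 12.0 | 24 |
| north | 15.0 | 29 |

(standard deviation of a reading: 2 percentage points)

- factor on the rate of making product when 50% of the substrate are converted if reagent is charged twice over
- factor on the rate when 50% of the substrate are converted if free catalyst is charged at 200 µM instead

- no earlier run changes the charge of free catalyst; that part of a forecast is a guess
- no earlier run changes the charge of reagent; that part of a forecast is a guess

I began by comparing the two earlier runs, which differed in substrate charge. South, with 10 mM of substrate under 12 mM of reagent, was still climbing at 80% after 15.0 min, which is 8.00 mM of product. North, with 40 mM, stopped climbing: it read 31% at 8.00 min and 29% at 15.0 min, which is 12.4 mM and 11.6 mM of product, about the reagent charge. So reagent was the limiting reagent in north, and the flask, with 20 mM against 12.0 mM, has the same limit.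

At 50% conversion the flask keeps 2.00 mM of reagent, and a double charge keeps 14.0 mM, so my first answer, guessing first order in reagent, was a factor of 7.00.

But south did not stay in the one-step world. I defined the fade as the mean second-order constant of south over its first reading divided by the same constant over its last, 1.45, a reading with its scatter, and larger than the 1 of a steady run. I expected a flask with a richer charge of reagent or free catalyst to reach 50% conversion sooner and so to meet less of that fade, and I went round once more: taking it to meet none of the fade, I multiplied by it. That gave 10.2 for reagent and, guessing first order in free catalyst, 14.5 for free catalyst.

The forecast said 9 (6 to 25) for reagent, noting “Catalyst decay or a higher order would raise it”, and 10 (3 to 14) for free catalyst, and I stood higher on both .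

The flask gave 9.96 and 15.3.

    substrate + reagent + free catalyst → product + free catalyst, rate k1*[substrate]*[reagent]*[free catalyst]/(1 + ([substrate]/sat1)) (46.2 mM, k = 24200 M⁻² s⁻¹)
    free catalyst → spent catalyst (k = 0.0613 min⁻¹)

Free catalyst passes into spent catalyst as the flask runs; with that step taken away, the rate at 50% conversion stands at 1.59 times the actual one. Over the plain charge ratios, the flask gained 1.42 with reagent and 1.53 with free catalyst, beside a fade of 1.45. With twice the free catalyst, the rate rose by a factor of 2.59, less than the 2.90 that the fade gives.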